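## Structural features

The target is a 19-membered carbocycle built from three rings: a cyclohexene (ring A) spiro-fused through its oxygen-bearing quaternary carbon to a 3-acyl tetronic acid (ring B), and a 2,3,4-trisubstituted thiolane (ring C). Ring C is tied to ring B by the ketone between thiolane C4 and tetronate C3. It is tied to ring A by an eleven-carbon chain that runs from the CH(CH3) on thiolane C3 through an isolated E-alkene, a secondary carbinol flanked by two CH2 groups, and an E,E-diene to the ring-A CH next to the spiro carbon. The stereocentres fall into two clusters: thiolane C2, C3 and C4 (all-trans) with the adjacent side-chain CH(CH3), and the spiro carbon with its neighbouring ring-A CH; the ring-A CH(CH3) and the chain carbinol stand alone. The fragile groups are the alpha-keto acid on C2 (alpha to sulfur, enolisable), the beta-thio ketone at C4 (retro-thia-Michael opening), the acidic tricarbonyl, and the sulfide itself. The sulfide forbids late oxidation of sulfur and hydrogenolysis, and it can attack a leaving group placed on either side arm. The real difficulty is the thiolane, whose three contiguous stereocentres carry three different carbon substituents, followed by closure of the large ring without base. The key step exploits the position of thiolane C2 between S1 and C3: the S1–C2 and C2–C3 bonds are both made by inserting the keto-ester carbene carbon into the S–C bond of a strained trans-2,3-disubstituted thietane that already holds the C3/C4 relationship.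

## Logic of the disconnections

**62 back to 59.** Only carbon–heteroatom bonds are changed: the dimethyl ketal and silyl ether (61), the methyl ester (60) and the tetronate methyl ether (59) are put back. The reason is that the keto acid, the tricarbonyl and the carbinol cannot pass through organometallic steps. The gain is a neutral macrocycle with no enolisable carbonyl next to thiolane C2. The demand is three orthogonal unmaskings that leave thiolane C4 untouched, with acid last.

**59 back to 58.** The single bond between the two alkenes of the diene is cut. It is an sp2–sp2 bond far from every stereocentre, and cutting it opens the macrocycle to a chain with an iodoalkene at one end and an alkenylstannane at the other. The forward step must close a 19-membered ring with retention at both alkenes under neutral conditions, in the presence of a sulfide.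

**58 back to 55 and 37 (through 57).** The bond between tetronate C3 and the ketone carbon is cut, and the ketone is taken back to a carbinol. This divides the molecule into the spiro half 55 and the thiolane–chain half 37. The forward step needs a C3 nucleophile (56) that adds to a beta-thio aldehyde at low temperature without enolising it, and a non-basic oxidation afterwards.

**37 back to 22 and 33 (through 36 and 35).** The isolated E-alkene is cut. The sulfone is placed on 33 and the aldehyde on 22, because a sulfone cannot be made by oxidation once the thiolane sulfur is present. The gain is a chain piece (33) that carries the carbinol stereocentre and the iodoalkene. The demand is E-selective olefination; the arm ether in 35 is then removed oxidatively and the alcohol 36 is oxidised.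

**22 back to 17 (through 20, 19 and 18).** One carbon is removed from the aldehyde arm, and the ketal is opened to the free keto ester. The arm is extended only at the aldehyde oxidation level, because a leaving group on that carbon would be attacked by the ring sulfur. The demand is that the ketal is formed while both arms carry acid-stable ethers, since a free arm hydroxyl would close a cyclic mixed ketal onto the keto ester.

**17 back to 13 and 15.** The S–C2 and C2–C3 bonds of the thiolane are cut and the carbene carbon with its keto ester is removed. One ring, two skeletal bonds and the C2 stereocentre are taken away at once, and the precursor has no alkene. Two changes are made to the precursor design, neither of which touches the disconnection: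
- The C3 arm of 13 carries a 4-methoxybenzyl ether instead of a silyl ether. It survives the acidic ketalisation, is orthogonal to the silyl ether on the other arm, and removes the need to exchange a benzyl ether by hydrogenolysis.
- 15 is the methyl ester, so that ketalisation in methanol cannot scramble esters.

The forward step needs sulfur-selective carbene capture, migration of the substituted ring carbon, and an all-trans outcome.

**13 back to 1, 4, 5 and 14.** The two C–S bonds of 13 are cut to the bis-sulfonate 11 of diol 10. The C–C bond between the carbinol carbon and its neighbour is then cut (9 to 7 and 3). The ring closes with inversion at the carbinol carbon, so a syn aldol relationship is needed. 3 comes from 1 by way of 2, 7 from 4 and 5, and 15 from 14. The demand is a reagent-controlled syn-aldol on a beta-alkoxy imide.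

**33 back to 23.** The C–S bond, the terminal C=C (to a hydroxyl carbon) and the two C–C bonds flanking the carbinol are cut in turn (32, 31, 29, 27, 26, 24). Both flanking bonds come from opening a three-carbon epoxide building block twice, so the carbinol configuration is bought, not made. The demand is selective cleavage of a terminal alkene beside an iodoalkene.

**55 back to 38, 41, 43 and 44.** The stannane goes back through 54, 53 and 52 to 51. The tetronate ring is cut at O1–C2 and C3–C4 to hydroxy ester 49, and the cyclohexene is cut by a [4+2] retron into diene 42 (from 40 and 41; 40 from 38) and dienophile 47 (from 45; 45 from 43 and 44). One cycloaddition must set the regiochemistry and all three ring-A stereocentres.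

## Other disconnections considered

**Alternative 1:** The cut is the tetronate C3–C4 bond, made after the lactone O1–C2 bond has already closed a 20-membered ring. In the forward step the beta-keto macrolactone A1 is deprotonated between its two carbonyls, and the enolate attacks the methyl ester on the spiro carbon across the ring (Dieckmann type, 5-exo-trig) to give A2.
- In favour: A2 is identical with 60. The chosen route reaches it only after lithiation and addition, oxidation of the carbinol, and O-demethylation. On the tetronate itself Alternative 1 is therefore the better plan by about three operations, and a doubly stabilised enolate is milder than a vinyllithium.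
- Against: A1 requires acylation of a hindered tertiary alcohol, either as a 20-membered lactonisation or intermolecularly with ring closure elsewhere. The thiolane C4 arm must be lengthened by two carbons, and the base acts on a molecule that holds a beta-thio ketone.
- Comparison: on structure it simplifies ring B and says nothing about ring C, so the thietane expansion would still be needed (equal on that point). On mechanism both are sound. On step economy the gain at the tetronate is likely to be spent on making A1.

**Alternative 2:** The cut is the bond between the spiro carbon and the adjacent ring-A CH. In the forward step the silyl ketene acetal of lactone A3 undergoes a [3,3] shift through a boat transition state; the lactone opens and the cyclohexene acid A4 is formed.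
- In favour: the quaternary centre and its neighbour are set by intramolecular chirality transfer. This does not depend on the regio-, exo- and facial selectivity of an intermolecular cycloaddition, and on predictability of mechanism it is the equal or the better of the Diels–Alder step used here.
- Against: A3 needs a stereodefined tertiary allylic carbinol and a Z-alkene, and the Z substituent points into the boat. A4 still has to be esterified, deprotected and annulated to the tetronate.
- Comparison: on structure it addresses ring A only. On step economy it is clearly longer than the single cycloaddition that gives 48.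

**Alternative 3:** The cuts are the bond from the spiro carbon to tetronate C4 and the O1–C2 lactone bond. In the forward step the lithiated acrylate A6 adds to ketone A5 and the alkoxide lactonises to A7.
- In favour: A7 is identical with 51 and is formed in one operation. This is equal to the one-step annulation of 49 used here, and better in that it needs no phosphorus reagent. Attack anti to the neighbouring chain should give the required configuration.
- Against: A5 is a beta,gamma-unsaturated ketone whose alpha stereocentre is both allylic and enolisable. Proton transfer to the basic vinyllithium, epimerisation and alkene migration compete with addition. Making A5 as a single enantiomer with its 1,4-related methyl centre is not simpler than the cycloaddition.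
- Comparison: on structure it is again confined to ring B. On mechanism it is a plain carbonyl addition, simpler than an ylide rearrangement. On step economy it is equal at best.

Key step: step 9

Remark 1: 4, 38 and 41 are taken to be catalogue compounds.
Remark 2: the trans-thietane, the all-trans thiolane and (S)-configured 1 were checked atom by atom against the target, and no error of connectivity or configuration was found; the changes made are the two spectator changes named above and the way the thietane is closed.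

## Steps

Step 1
Reactants: 1 methyl (2S)-3-hydroxy-2-methylpropanoate
Product: 2 methyl (2S)-3-[(tert-butyldiphenylsilyl)oxy]-2-methylpropanoate
Conditions: TBDPSCl, imidazole, DMF, 0 °C to rt
Reagents that add atoms: tert-butyl(chloro)diphenylsilane, CC(C)(C)[Si](Cl)(c1ccccc1)c1ccccc1
Why: Imidazole-promoted O-silylation of a primary alcohol; the stereocentre is not involved, and this silyl ether later survives acid, the carbene step and ketalisation.

Step 2
Reactants: 2 methyl (2S)-3-[(tert-butyldiphenylsilyl)oxy]-2-methylpropanoate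
Product: 3 (2S)-3-[(tert-butyldiphenylsilyl)oxy]-2-methylpropanal
Conditions: i-Bu2AlH (1.1 equiv), CH2Cl2, −78 °C; aq. potassium sodium tartrate; used crude
Reagents that add atoms: none
Why: Partial ester reduction through the aluminium hemiacetal, which is stable at −78 °C; the alpha stereocentre is kept by using the aldehyde without chromatography.

Step 3
Reactants: 4 3-[(4-methoxybenzyl)oxy]propanoic acid; 5 (4S)-4-benzyl-1,3-oxazolidin-2-one
Product: 7 (4S)-4-benzyl-3-{3-[(4-methoxybenzyl)oxy]propanoyl}-1,3-oxazolidin-2-one, via mixed pivalic anhydride 6 (not isolated)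
Conditions: t-BuCOCl, Et3N, THF, −20 °C; then 5, LiCl, −20 °C to rt
Reagents that add atoms: none
Why: N-acylation of the oxazolidinone by a mixed anhydride with LiCl activation, the standard entry to an acyl imide for an Evans aldol reaction.

Step 4
Reactants: 7 (4S)-4-benzyl-3-{3-[(4-methoxybenzyl)oxy]propanoyl}-1,3-oxazolidin-2-one; 3 (2S)-3-[(tert-butyldiphenylsilyl)oxy]-2-methylpropanal
Product: 9 (4S)-4-benzyl-3-[(2S,3R,4S)-5-[(tert-butyldiphenylsilyl)oxy]-3-hydroxy-2-{[(4-methoxybenzyl)oxy]methyl}-4-methylpentanoyl]-1,3-oxazolidin-2-one, via dibutylboron enolate 8 (not isolated)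
Conditions: Bu2BOTf, i-Pr2NEt, CH2Cl2, −78 °C; then 3, −78 to −20 °C; pH 7 buffer (KH2PO4/K2HPO4), MeOH, H2O2, 0 °C
Reagents that add atoms: none
Why: Evans syn-aldol: the (Z)-boron enolate reacts through a closed chair (Zimmerman–Traxler) transition state on the face away from the benzyl group, which sets C2 (S) and C3 (R) of the chain. The auxiliary has to override the preference of a (Z)-enolate for the other face of the alpha-methyl aldehyde, and the covalent boron enolate formed at −78 °C should not expel the beta-alkoxy group.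

Step 5
Reactants: 9 (4S)-4-benzyl-3-[(2S,3R,4S)-5-[(tert-butyldiphenylsilyl)oxy]-3-hydroxy-2-{[(4-methoxybenzyl)oxy]methyl}-4-methylpentanoyl]-1,3-oxazolidin-2-one
Product: 10 (2S,3R,4S)-5-[(tert-butyldiphenylsilyl)oxy]-2-{[(4-methoxybenzyl)oxy]methyl}-4-methylpentane-1,3-diol
Conditions: LiBH4, MeOH (1 equiv), THF, 0 °C
Reagents that add atoms: none
Why: Reductive cleavage of the imide to the primary alcohol with release of the auxiliary; the benzyl-type ether cannot migrate, so the two hydroxymethyl arms on C2 stay distinct.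

Step 6
Reactants: 10 (2S,3R,4S)-5-[(tert-butyldiphenylsilyl)oxy]-2-{[(4-methoxybenzyl)oxy]methyl}-4-methylpentane-1,3-diol
Product: 11 (2R,3R,4S)-5-[(tert-butyldiphenylsilyl)oxy]-2-{[(4-methoxybenzyl)oxy]methyl}-4-methylpentane-1,3-diyl dimethanesulfonate
Conditions: MsCl (2.5 equiv), Et3N, DMAP (cat.), CH2Cl2, 0 °C
Reagents that add atoms: methanesulfonyl chloride, CS(Cl)(=O)=O
Why: O-sulfonylation of both hydroxyls through the sulfene, which also reaches the hindered secondary alcohol; no C–O bond is broken, so all centres keep their spatial arrangement.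

Step 7
Reactants: 11 (2R,3R,4S)-5-[(tert-butyldiphenylsilyl)oxy]-2-{[(4-methoxybenzyl)oxy]methyl}-4-methylpentane-1,3-diyl dimethanesulfonate
Product: 13 (2S,3R)-2-{(2S)-1-[(tert-butyldiphenylsilyl)oxy]propan-2-yl}-3-{[(4-methoxybenzyl)oxy]methyl}thietane, via sodium thiolate 12 (not isolated)
Conditions: Na2S·9H2O (1.5 equiv), DMF, 0.02 M, 60 °C
Reagents that add atoms: sodium sulfide nonahydrate, [Na+].[Na+].[S-2]
Why: Thietane synthesis by double nucleophilic displacement on a 1,3-disulfonate: sulfide displaces the primary mesylate, and thiolate 12 then closes 4-exo-tet on the secondary mesylate with inversion. The inversion turns the syn aldol relationship into the trans-2,3-disubstituted ring.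

Step 8
Reactants: 14 methyl chlorooxoacetate
Product: 15 methyl 3-diazo-2-oxopropanoate
Conditions: Me3SiCHN2 (2.0 M in hexanes, 1.2 equiv), MeCN–THF, 0 °C to rt; used as a solution
Reagents that add atoms: (trimethylsilyl)diazomethane, C[Si](C)(C)C=[N+]=[N-]
Why: C-acylation of the diazoalkane by the acid chloride with loss of Me3SiCl (diazo ketone synthesis of the Arndt–Eistert type); this avoids gaseous diazomethane, and the acceptor-substituted diazo ketone is kept in solution.

Step 9
Reactants: 13 (2S,3R)-2-{(2S)-1-[(tert-butyldiphenylsilyl)oxy]propan-2-yl}-3-{[(4-methoxybenzyl)oxy]methyl}thietane; 15 methyl 3-diazo-2-oxopropanoate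
Product: 17 methyl 2-[(2S,3S,4R)-3-{(2R)-1-[(tert-butyldiphenylsilyl)oxy]propan-2-yl}-4-{[(4-methoxybenzyl)oxy]methyl}thiolan-2-yl]-2-oxoacetate (all-trans), via sulfonium ylide 16 (not isolated)
Conditions: Rh2(OAc)4 (2 mol %), ClCH2CH2Cl, 60 °C, 15 (1.5 equiv) added over 6 h; then Et3N (0.2 equiv), rt
Reagents that add atoms: none
Why: Rh2(OAc)4 (divalent rhodium) decomposes 15 to an electrophilic acyl carbene, which the thietane sulfur captures to give the acyl-stabilised sulfonium ylide 16; this forms the S–C2 bond of the thiolane. Relief of four-ring strain then cleaves the bond from sulfur to the ring carbon that bears the branched chain, and this carbon recombines at the ylide carbon in a [1,2] Stevens shift, which forms the C2–C3 bond. The closest known reaction type is the metal-carbene ring expansion of thietanes to thiolanes through sulfonium ylides. The five-membered ring closes by recombination of a tethered radical pair, a one-carbon ring enlargement, so no exo or endo ionic closure is involved. The migrating carbon should keep its configuration within the solvent cage, and if it planarises it should reclose anti to the neighbouring substituent, so the trans relationship of the thietane becomes C3/C4 trans. The new stereocentre C2 is set by the adjacent C3 substituent; because it is alpha to the keto ester, the triethylamine finish equilibrates it to the all-trans isomer. The step needs sulfur capture in preference to ether oxygen or arene (secured by the soft, strained sulfide and slow addition of 15) and migration of the substituted carbon, not the ring CH2 (secured by radical stability). Cyclopropanation cannot occur, because 13 has no alkene.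

Step 10
Reactants: 17 methyl 2-[(2S,3S,4R)-3-{(2R)-1-[(tert-butyldiphenylsilyl)oxy]propan-2-yl}-4-{[(4-methoxybenzyl)oxy]methyl}thiolan-2-yl]-2-oxoacetate
Product: 18 methyl 2-[(2S,3S,4R)-3-{(2R)-1-[(tert-butyldiphenylsilyl)oxy]propan-2-yl}-4-{[(4-methoxybenzyl)oxy]methyl}thiolan-2-yl]-2,2-dimethoxyacetate
Conditions: HC(OMe)3, MeOH, camphorsulfonic acid (10 mol %), 45 °C
Reagents that add atoms: trimethyl orthoformate, COC(OC)OC; methanol, CO
Why: Acid-catalysed ketalisation of the activated ketone, with the orthoformate as water scavenger; after this, C2 no longer has an enolisable carbonyl next to it and its configuration is fixed. Both arm ethers are stable to catalytic sulfonic acid in methanol, so no arm hydroxyl is freed that could close a cyclic mixed ketal.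

Step 11
Reactants: 18 methyl 2-[(2S,3S,4R)-3-{(2R)-1-[(tert-butyldiphenylsilyl)oxy]propan-2-yl}-4-{[(4-methoxybenzyl)oxy]methyl}thiolan-2-yl]-2,2-dimethoxyacetate
Product: 19 methyl 2-[(2S,3S,4R)-3-[(2R)-1-hydroxypropan-2-yl]-4-{[(4-methoxybenzyl)oxy]methyl}thiolan-2-yl]-2,2-dimethoxyacetate
Conditions: Bu4NF, AcOH (1:1), THF, 0 °C to rt
Reagents that add atoms: none
Why: Fluoride-induced desilylation; the acetic acid buffer keeps the alkoxide concentration low, so the hydroxyl does not attack the ester, and the ketal is inert without strong acid.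

Step 12
Reactants: 19 methyl 2-[(2S,3S,4R)-3-[(2R)-1-hydroxypropan-2-yl]-4-{[(4-methoxybenzyl)oxy]methyl}thiolan-2-yl]-2,2-dimethoxyacetate
Product: 20 methyl 2,2-dimethoxy-2-[(2S,3S,4R)-4-{[(4-methoxybenzyl)oxy]methyl}-3-[(2R)-1-oxopropan-2-yl]thiolan-2-yl]acetate
Conditions: Dess–Martin periodinane, NaHCO3, CH2Cl2, 0 °C to rt
Reagents that add atoms: none
Why: Dess–Martin oxidation of a primary alcohol under buffered, non-basic conditions; dialkyl sulfides are not oxidised at a useful rate, and the alpha-branched aldehyde is not epimerised.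

Step 13
Reactants: 20 methyl 2,2-dimethoxy-2-[(2S,3S,4R)-4-{[(4-methoxybenzyl)oxy]methyl}-3-[(2R)-1-oxopropan-2-yl]thiolan-2-yl]acetate
Product: 22 methyl 2,2-dimethoxy-2-[(2S,3S,4R)-4-{[(4-methoxybenzyl)oxy]methyl}-3-[(2S)-4-oxobutan-2-yl]thiolan-2-yl]acetate, via methyl enol ether 21 (not isolated)
Conditions: Ph3P(CH2OMe)Cl, KN(SiMe3)2, THF, 0 °C; then 20, −78 to 0 °C; crude 21, then 1 M HCl, THF, rt
Reagents that add atoms: (methoxymethyl)triphenylphosphonium chloride, COC[P+](c1ccccc1)(c1ccccc1)c1ccccc1.[Cl-]; water, O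
Why: Wittig methoxymethylenation followed by enol ether hydrolysis, a one-carbon homologation that never places a leaving group on the arm, so the ring sulfur cannot displace anything. The ylide adds to the aldehyde faster than it enolises it at low temperature, and the hindered ester, the deactivated ketal and the 4-methoxybenzyl ether survive dilute acid.

Step 14
Reactants: 23 (2R)-2-(chloromethyl)oxirane [(R)-epichlorohydrin]
Product: 24 (2R)-1-chloropent-4-en-2-ol
Conditions: CH2=CHMgBr, CuI (10 mol %), THF, −40 to −20 °C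
Reagents that add atoms: vinylmagnesium bromide, C=C[Mg]Br
Why: Copper-catalysed SN2 opening of the epoxide at its unsubstituted carbon by the vinyl Grignard reagent; the stereocentre keeps its C–O bond.

Step 15
Reactants: 24 (2R)-1-chloropent-4-en-2-ol
Product: 26 (4R)-hept-1-en-6-yn-4-ol, via allyloxirane 25 (not isolated)
Conditions: HC≡CLi·H2NCH2CH2NH2 (3 equiv), DMSO, 0 °C to rt
Reagents that add atoms: lithium acetylide–ethylenediamine complex, [Li]C#C.NCCN
Why: The base closes the chlorohydrin to epoxide 25 (3-exo-tet), and acetylide opens it at the terminal carbon (SN2); neither event touches the carbinol C–O bond.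

Step 16
Reactants: 26 (4R)-hept-1-en-6-yn-4-ol
Product: 27 tert-butyl{[(4R)-hept-1-en-6-yn-4-yl]oxy}dimethylsilane
Conditions: TBSCl, imidazole, DMF, rt
Reagents that add atoms: tert-butyl(chloro)dimethylsilane, CC(C)(C)[Si](C)(C)Cl
Why: Silylation of the secondary alcohol; this ether lasts to the final acid step.

Step 17
Reactants: 27 tert-butyl{[(4R)-hept-1-en-6-yn-4-yl]oxy}dimethylsilane
Product: 29 tert-butyl{[(1E,4R)-1-iodohepta-1,6-dien-4-yl]oxy}dimethylsilane, via alkenylzirconocene chloride 28 (not isolated)
Conditions: Cp2Zr(H)Cl (1.2 equiv), THF, rt; then I2, 0 °C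
Reagents that add atoms: iodine, II
Why: Hydrozirconation: syn addition of Zr–H to the terminal alkyne, which reacts faster than the monosubstituted alkene, places zirconium at the terminus; iodinolysis with retention gives the E-iodoalkene.

Step 18
Reactants: 29 tert-butyl{[(1E,4R)-1-iodohepta-1,6-dien-4-yl]oxy}dimethylsilane
Product: 31 (3S,5E)-3-[(tert-butyldimethylsilyl)oxy]-6-iodohex-5-en-1-ol, via aldehyde 30 (not isolated)
Conditions: OsO4 (2 mol %), NaIO4, 2,6-lutidine, dioxane–H2O, rt; then NaBH4, MeOH, 0 °C
Reagents that add atoms: sodium periodate, [Na+].[O-]I(=O)(=O)=O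
Why: Lemieux–Johnson cleavage: catalytic OsO4 dihydroxylates the electron-richer terminal alkene in preference to the iodoalkene, and periodate cleaves the diol. The beta-silyloxy aldehyde 30 is reduced at once so that it cannot eliminate.

Step 19
Reactants: 31 (3S,5E)-3-[(tert-butyldimethylsilyl)oxy]-6-iodohex-5-en-1-ol
Product: 32 5-{[(3S,5E)-3-[(tert-butyldimethylsilyl)oxy]-6-iodohex-5-en-1-yl]sulfanyl}-1-phenyl-1H-tetrazole
Conditions: 1-phenyl-1H-tetrazole-5-thiol, PPh3, DIAD, THF, 0 °C to rt
Reagents that add atoms: 1-phenyl-1H-tetrazole-5-thiol, Sc1nnnn1-c1ccccc1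
Why: Mitsunobu thioetherification of a primary alcohol with an acidic heteroaryl thiol.

Step 20
Reactants: 32 5-{[(3S,5E)-3-[(tert-butyldimethylsilyl)oxy]-6-iodohex-5-en-1-yl]sulfanyl}-1-phenyl-1H-tetrazole
Product: 33 5-{[(3S,5E)-3-[(tert-butyldimethylsilyl)oxy]-6-iodohex-5-en-1-yl]sulfonyl}-1-phenyl-1H-tetrazole
Conditions: (NH4)6Mo7O24·4H2O (10 mol %), 30% H2O2, EtOH, 0 °C to rt
Reagents that add atoms: hydrogen peroxide, OO
Why: Molybdate-catalysed peroxide oxidation of sulfide to sulfone, with iodoalkene and silyl ether inert; this is the only sulfur oxidation of the route and it is done before the thiolane is present.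

Step 21
Reactants: 33 5-{[(3S,5E)-3-[(tert-butyldimethylsilyl)oxy]-6-iodohex-5-en-1-yl]sulfonyl}-1-phenyl-1H-tetrazole; 22 methyl 2,2-dimethoxy-2-[(2S,3S,4R)-4-{[(4-methoxybenzyl)oxy]methyl}-3-[(2S)-4-oxobutan-2-yl]thiolan-2-yl]acetate
Product: 35 methyl 2-[(2S,3S,4R)-3-{(2S,4E,7R,9E)-7-[(tert-butyldimethylsilyl)oxy]-10-iododeca-4,9-dien-2-yl}-4-{[(4-methoxybenzyl)oxy]methyl}thiolan-2-yl]-2,2-dimethoxyacetate, via potassium sulfonyl carbanion 34 (not isolated)
Conditions: 33, KN(SiMe3)2, DME, −78 °C; then 22, −78 °C to rt
Reagents that add atoms: none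
Why: Julia–Kocienski olefination: the metalated sulfone adds to the aldehyde, and Smiles rearrangement followed by loss of SO2 and tetrazololate gives the alkene. The potassium counter-ion in DME favours the open transition state that leads to the E isomer, and the E-iodoalkene tolerates the amide base at −78 °C.

Step 22
Reactants: 35 methyl 2-[(2S,3S,4R)-3-{(2S,4E,7R,9E)-7-[(tert-butyldimethylsilyl)oxy]-10-iododeca-4,9-dien-2-yl}-4-{[(4-methoxybenzyl)oxy]methyl}thiolan-2-yl]-2,2-dimethoxyacetate
Product: 36 methyl 2-[(2S,3S,4R)-3-{(2S,4E,7R,9E)-7-[(tert-butyldimethylsilyl)oxy]-10-iododeca-4,9-dien-2-yl}-4-(hydroxymethyl)thiolan-2-yl]-2,2-dimethoxyacetate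
Conditions: DDQ (1.5 equiv), CH2Cl2–pH 7 buffer (KH2PO4/K2HPO4) 10:1, 0 °C
Reagents that add atoms: none
Why: Oxidative cleavage of the 4-methoxybenzyl ether by benzylic hydride abstraction and hydrolysis of the oxocarbenium ion; dialkyl sulfide, isolated alkene, iodoalkene, silyl ether and ketal are tolerated under buffered conditions, and no conjugated diene is present yet.

Step 23
Reactants: 36 methyl 2-[(2S,3S,4R)-3-{(2S,4E,7R,9E)-7-[(tert-butyldimethylsilyl)oxy]-10-iododeca-4,9-dien-2-yl}-4-(hydroxymethyl)thiolan-2-yl]-2,2-dimethoxyacetate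
Product: 37 methyl 2-[(2S,3S,4R)-3-{(2S,4E,7R,9E)-7-[(tert-butyldimethylsilyl)oxy]-10-iododeca-4,9-dien-2-yl}-4-formylthiolan-2-yl]-2,2-dimethoxyacetate
Conditions: Dess–Martin periodinane, NaHCO3, CH2Cl2, 0 °C; used directly
Reagents that add atoms: none
Why: Dess–Martin oxidation; the absence of base protects the beta-thio aldehyde from epimerisation at C4 and from retro-thia-Michael ring opening.

Step 24
Reactants: 38 tert-butyl(but-3-yn-1-yloxy)dimethylsilane
Product: 40 tert-butyl{[(3E)-4-iodobut-3-en-1-yl]oxy}dimethylsilane, via alkenylzirconocene chloride 39 (not isolated)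
Conditions: Cp2Zr(H)Cl, THF, rt; then I2, 0 °C
Reagents that add atoms: iodine, II
Why: Hydrozirconation–iodination of a terminal alkyne (syn addition, retention on iodinolysis) gives the E-iodoalkene.

Step 25
Reactants: 40 tert-butyl{[(3E)-4-iodobut-3-en-1-yl]oxy}dimethylsilane; 41 (2Z)-but-2-en-2-ylboronic acid
Product: 42 tert-butyl{[(3E,5E)-5-methylhepta-3,5-dien-1-yl]oxy}dimethylsilane
Conditions: Pd(PPh3)4 (5 mol %), aq. K3PO4, THF, 50 °C
Reagents that add atoms: none
Why: Suzuki–Miyaura coupling of two alkenyl partners with retention at both, which gives the E,E-diene with the two methyl groups cis on the trisubstituted alkene.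

Step 26
Reactants: 43 (2R)-2-hydroxypropanoic acid [(R)-lactic acid]; 44 2,2-dimethylpropanal
Product: 45 (2R,5R)-2-tert-butyl-5-methyl-1,3-dioxolan-4-one
Conditions: TsOH·H2O (cat.), H2SO4 (cat.), pentane, reflux, water separator; crystallisation of the cis isomer
Reagents that add atoms: none
Why: Acid-catalysed acetalisation of the alpha-hydroxy acid; the cis acetal is favoured and crystallises, so the lactic acid stereocentre is copied onto the acetal carbon.

Step 27
Reactants: 45 (2R,5R)-2-tert-butyl-5-methyl-1,3-dioxolan-4-one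
Product: 47 (2R)-2-tert-butyl-5-methylidene-1,3-dioxolan-4-one, via bromodioxolanone 46 (not isolated)
Conditions: NBS, AIBN (cat.), PhCF3, 80 °C; filter; then Et3N, Et2O, 0 °C to rt
Reagents that add atoms: none
Why: Radical bromination at the tertiary captodative C5–H and E2 dehydrobromination; the acetal carbon remains as the only stereocentre and will direct the cycloaddition.

Step 28
Reactants: 42 tert-butyl{[(3E,5E)-5-methylhepta-3,5-dien-1-yl]oxy}dimethylsilane; 47 (2R)-2-tert-butyl-5-methylidene-1,3-dioxolan-4-one
Product: 48 (2R,5S,6R,9R)-2-tert-butyl-6-{2-[(tert-butyldimethylsilyl)oxy]ethyl}-8,9-dimethyl-1,3-dioxaspiro[4.5]dec-7-en-4-one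
Conditions: toluene, BHT (cat.), 100 °C, sealed tube
Reagents that add atoms: none
Why: Thermal Diels–Alder reaction in which the internal methyl and the C4 alkyl group make the CH(CH3) terminus of the diene the more nucleophilic one, so it bonds to the CH2 of the dienophile. The exo mode with respect to the lactone carbonyl, usual for this type of alpha-oxy acrylate, places the ring oxygen cis to both diene substituents. Addition anti to the tert-butyl group sets the absolute configuration of all three new centres.

Step 29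
Reactants: 48 (2R,5S,6R,9R)-2-tert-butyl-6-{2-[(tert-butyldimethylsilyl)oxy]ethyl}-8,9-dimethyl-1,3-dioxaspiro[4.5]dec-7-en-4-one
Product: 49 methyl (1S,2R,5R)-2-{2-[(tert-butyldimethylsilyl)oxy]ethyl}-1-hydroxy-4,5-dimethylcyclohex-3-ene-1-carboxylate
Conditions: K2CO3 (cat.), MeOH, 0 °C to rt
Reagents that add atoms: methanol, CO
Why: Methanolysis of the acetal lactone (transesterification); the hemiacetal that is released loses 2,2-dimethylpropanal and leaves the tertiary alpha-hydroxy ester with the quaternary centre unchanged.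

Step 30
Reactants: 49 methyl (1S,2R,5R)-2-{2-[(tert-butyldimethylsilyl)oxy]ethyl}-1-hydroxy-4,5-dimethylcyclohex-3-ene-1-carboxylate
Product: 51 (5S,6R,9R)-6-{2-[(tert-butyldimethylsilyl)oxy]ethyl}-4-methoxy-8,9-dimethyl-1-oxaspiro[4.5]deca-3,7-dien-2-one, via acyl ylide 50 (not isolated)
Conditions: Ph3P=C=C=O (1.5 equiv), toluene, reflux
Reagents that add atoms: (triphenylphosphoranylidene)ketene, O=C=C=P(c1ccccc1)(c1ccccc1)c1ccccc1
Why: Domino addition–intramolecular Wittig reaction: the tertiary alcohol adds across the ketene C=C to give ester ylide 50, which olefinates the neighbouring ester carbonyl. The ester methoxy group becomes the 4-methoxy group, so the tetronate arrives O-protected with C3–H free for lithiation.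

Step 31
Reactants: 51 (5S,6R,9R)-6-{2-[(tert-butyldimethylsilyl)oxy]ethyl}-4-methoxy-8,9-dimethyl-1-oxaspiro[4.5]deca-3,7-dien-2-one
Product: 52 (5S,6R,9R)-6-(2-hydroxyethyl)-4-methoxy-8,9-dimethyl-1-oxaspiro[4.5]deca-3,7-dien-2-one
Conditions: camphorsulfonic acid (10 mol %), MeOH–CH2Cl2, 0 °C
Reagents that add atoms: none
Why: Acid-catalysed methanolysis of a primary silyl ether; the methyl tetronate, a vinylogous carbonate, is stable to mild acid.

Step 32
Reactants: 52 (5S,6R,9R)-6-(2-hydroxyethyl)-4-methoxy-8,9-dimethyl-1-oxaspiro[4.5]deca-3,7-dien-2-one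
Product: 53 2-[(5S,6R,9R)-4-methoxy-8,9-dimethyl-2-oxo-1-oxaspiro[4.5]deca-3,7-dien-6-yl]acetaldehyde
Conditions: Dess–Martin periodinane, NaHCO3, CH2Cl2, 0 °C
Reagents that add atoms: none
Why: Dess–Martin oxidation of the primary alcohol; the neutral conditions avoid migration of the ring alkene toward the new aldehyde.

Step 33
Reactants: 53 2-[(5S,6R,9R)-4-methoxy-8,9-dimethyl-2-oxo-1-oxaspiro[4.5]deca-3,7-dien-6-yl]acetaldehyde
Product: 54 (5S,6R,9R)-6-[(2E)-3-iodoprop-2-en-1-yl]-4-methoxy-8,9-dimethyl-1-oxaspiro[4.5]deca-3,7-dien-2-one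
Conditions: CrCl2 (6 equiv), CHI3 (2 equiv), THF–dioxane 1:6, 0 °C to rt
Reagents that add atoms: iodoform, IC(I)I
Why: Takai olefination: the geminal dichromium species formed from CHI3 and CrCl2 (divalent chromium) adds to the aldehyde and eliminates to the E-iodoalkene; lactone and enol ether are inert to this mild reductant.

Step 34
Reactants: 54 (5S,6R,9R)-6-[(2E)-3-iodoprop-2-en-1-yl]-4-methoxy-8,9-dimethyl-1-oxaspiro[4.5]deca-3,7-dien-2-one
Product: 55 (5S,6R,9R)-4-methoxy-8,9-dimethyl-6-[(2E)-3-(tributylstannyl)prop-2-en-1-yl]-1-oxaspiro[4.5]deca-3,7-dien-2-one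
Conditions: Bu3SnSnBu3 (2 equiv), Pd(PPh3)4 (5 mol %), toluene, 80 °C
Reagents that add atoms: hexabutyldistannane, CCCC[Sn](CCCC)(CCCC)[Sn](CCCC)(CCCC)CCCC
Why: Palladium-catalysed stannylation: oxidative addition of the iodoalkene to zerovalent palladium, transmetalation with the distannane and reductive elimination with retention of the E geometry. The excess of distannane suppresses coupling of the product with unreacted iodide.

Step 35
Reactants: 55 (5S,6R,9R)-4-methoxy-8,9-dimethyl-6-[(2E)-3-(tributylstannyl)prop-2-en-1-yl]-1-oxaspiro[4.5]deca-3,7-dien-2-one; 37 methyl 2-[(2S,3S,4R)-3-{(2S,4E,7R,9E)-7-[(tert-butyldimethylsilyl)oxy]-10-iododeca-4,9-dien-2-yl}-4-formylthiolan-2-yl]-2,2-dimethoxyacetate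
Product: 57 secondary carbinol (both epimers) in which thiolane C4 of 37 carries CH(OH) bonded to tetronate C3 of 55, via lithiated tetronate 56 (not isolated)
Conditions: 55, LiN(i-Pr)2 (1.05 equiv), THF, −78 °C; then 37, −78 °C; sat. NH4Cl
Reagents that add atoms: none
Why: Vinylic lithiation at tetronate C3, between the lactone carbonyl and the methoxy group, followed by 1,2-addition to the aldehyde at −78 °C, the established way to 3-acyl tetronates. The new carbinol centre does not matter because it is oxidised next, and the stannane, the iodoalkene and the hindered ketal ester are inert to the stabilised vinyllithium.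

Step 36
Reactants: 57 secondary carbinol (both epimers)
Product: 58 ketone in which thiolane C4 and tetronate C3 are joined by C=O (seco compound carrying the iodoalkene and the alkenylstannane)
Conditions: Dess–Martin periodinane, NaHCO3, CH2Cl2, 0 °C to rt
Reagents that add atoms: none
Why: Dess–Martin oxidation of the secondary alcohol to the 3-acyl-4-methoxy tetronate; the buffer prevents protodestannylation, and the absence of base protects the beta-thio ketone.

Step 37
Reactants: 58 seco ketone carrying the iodoalkene and the alkenylstannane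
Product: 59 protected macrocycle (tetronate methyl ether, carbinol tert-butyldimethylsilyl ether, keto acid as dimethyl ketal methyl ester; configured as 62)
Conditions: Pd2(dba)3 (10 mol %), AsPh3 (40 mol %), DMF, 1 mM, rt to 40 °C
Reagents that add atoms: none
Why: Intramolecular Stille coupling at high dilution: oxidative addition of the iodoalkene to zerovalent palladium, transmetalation from the alkenylstannane (accelerated by the weakly bound arsine) and reductive elimination with retention at both alkenes. This gives the E,E-diene and closes the 19-membered ring under neutral conditions.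

Step 38
Reactants: 59 protected macrocycle
Product: 60 macrocyclic 3-acyl tetronic acid with the carbinol silyl ether and the dimethyl ketal methyl ester still in place
Conditions: LiCl (10 equiv), DMSO, 55 °C; dilute acid work-up
Reagents that add atoms: none
Why: SN2 demethylation of the vinylogous methyl carbonate by chloride; the acyl tetronate is a very good leaving group, so the hindered methyl ester and the ketal are not touched at this temperature.

Step 39
Reactants: 60 macrocyclic tetronic acid (ketal methyl ester)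
Product: 61 macrocyclic tetronic acid carrying the 2,2-dimethoxy acetic acid unit and the carbinol silyl ether
Conditions: LiOH·H2O (5 equiv), THF–MeOH–H2O, rt to 40 °C; then pH 3
Reagents that add atoms: lithium hydroxide monohydrate, [Li+].[OH-].O
Why: Saponification of the inductively activated alpha,alpha-dialkoxy ester; the tetronic acid is present as its delocalised anion, which shields the tricarbonyl and the adjacent C4–H from hydroxide.

Step 40
Reactants: 61 ketal acid with silyl ether
Product: 62 target, CNP0224658.3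
Conditions: CF3CO2H–H2O–THF, rt
Reagents that add atoms: water, O
Why: Acid-catalysed hydrolysis of the dimethyl ketal with cleavage of the silyl ether in the same operation; acid comes last, so the alpha-keto acid, enolisable next to sulfur, never meets base.

## Compound list

1 | methyl (2S)-3-hydroxy-2-methylpropanoate | C[C@@H](CO)C(=O)OC | starting material
2 | methyl (2S)-3-[(tert-butyldiphenylsilyl)oxy]-2-methylpropanoate | C[C@@H](CO[Si](c1ccccc1)(c1ccccc1)C(C)(C)C)C(=O)OC | intermediate
3 | (2S)-3-[(tert-butyldiphenylsilyl)oxy]-2-methylpropanal | C[C@@H](CO[Si](c1ccccc1)(c1ccccc1)C(C)(C)C)C=O | intermediate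
4 | 3-[(4-methoxybenzyl)oxy]propanoic acid | COc1ccc(COCCC(=O)O)cc1 | starting material
5 | (4S)-4-benzyl-1,3-oxazolidin-2-one | O=C1N[C@@H](Cc2ccccc2)CO1 | starting material
6 | 3-[(4-methoxybenzyl)oxy]propanoic pivalic anhydride | COc1ccc(COCCC(=O)OC(=O)C(C)(C)C)cc1 | intermediate
7 | (4S)-4-benzyl-3-{3-[(4-methoxybenzyl)oxy]propanoyl}-1,3-oxazolidin-2-one | COc1ccc(COCCC(=O)N2[C@@H](Cc3ccccc3)COC2=O)cc1 | intermediate
8 | (Z)-dibutylboron enolate of 7 | CCCCB(CCCC)O/C(=C\COCc1ccc(OC)cc1)N1[C@@H](Cc2ccccc2)COC1=O | intermediate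
9 | (4S)-4-benzyl-3-[(2S,3R,4S)-5-[(tert-butyldiphenylsilyl)oxy]-3-hydroxy-2-{[(4-methoxybenzyl)oxy]methyl}-4-methylpentanoyl]-1,3-oxazolidin-2-one | O=C1OC[C@H](Cc2ccccc2)N1C(=O)[C@@H](COCc1ccc(OC)cc1)[C@H](O)[C@@H](C)CO[Si](c1ccccc1)(c1ccccc1)C(C)(C)C | intermediate
10 | (2S,3R,4S)-5-[(tert-butyldiphenylsilyl)oxy]-2-{[(4-methoxybenzyl)oxy]methyl}-4-methylpentane-1,3-diol | OC[C@@H](COCc1ccc(OC)cc1)[C@H](O)[C@@H](C)CO[Si](c1ccccc1)(c1ccccc1)C(C)(C)C | intermediate
11 | (2R,3R,4S)-5-[(tert-butyldiphenylsilyl)oxy]-2-{[(4-methoxybenzyl)oxy]methyl}-4-methylpentane-1,3-diyl dimethanesulfonate | CS(=O)(=O)OC[C@@H](COCc1ccc(OC)cc1)[C@H](OS(C)(=O)=O)[C@@H](C)CO[Si](c1ccccc1)(c1ccccc1)C(C)(C)C | intermediate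
12 | sodium thiolate from displacement of the primary mesylate of 11 (secondary mesylate intact) | [Na+].[S-]C[C@@H](COCc1ccc(OC)cc1)[C@H](OS(C)(=O)=O)[C@@H](C)CO[Si](c1ccccc1)(c1ccccc1)C(C)(C)C | intermediate
13 | (2S,3R)-2-{(2S)-1-[(tert-butyldiphenylsilyl)oxy]propan-2-yl}-3-{[(4-methoxybenzyl)oxy]methyl}thietane (trans) | CC(C)(C)[Si](c1ccccc1)(c1ccccc1)OC[C@H](C)[C@@H]1SC[C@H]1COCc1ccc(OC)cc1 | intermediate
14 | methyl chlorooxoacetate | COC(=O)C(Cl)=O | starting material
15 | methyl 3-diazo-2-oxopropanoate | COC(=O)C(=O)C=[N+]=[N-] | intermediate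
16 | thietanium ylide of 13 bearing the CH–CO–CO2CH3 carbanion on sulfur | CC(C)(C)[Si](c1ccccc1)(c1ccccc1)OC[C@H](C)[C@@H]1[S+]([CH-]C(=O)C(=O)OC)C[C@H]1COCc1ccc(OC)cc1 | intermediate
17 | methyl 2-[(2S,3S,4R)-3-{(2R)-1-[(tert-butyldiphenylsilyl)oxy]propan-2-yl}-4-{[(4-methoxybenzyl)oxy]methyl}thiolan-2-yl]-2-oxoacetate | CC(C)(C)[Si](c1ccccc1)(c1ccccc1)OC[C@H](C)[C@@H]1[C@@H](C(=O)C(=O)OC)SC[C@H]1COCc1ccc(OC)cc1 | intermediate
18 | methyl 2-[(2S,3S,4R)-3-{(2R)-1-[(tert-butyldiphenylsilyl)oxy]propan-2-yl}-4-{[(4-methoxybenzyl)oxy]methyl}thiolan-2-yl]-2,2-dimethoxyacetate | CC(C)(C)[Si](c1ccccc1)(c1ccccc1)OC[C@H](C)[C@@H]1[C@@H](C(OC)(OC)C(=O)OC)SC[C@H]1COCc1ccc(OC)cc1 | intermediate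
19 | methyl 2-[(2S,3S,4R)-3-[(2R)-1-hydroxypropan-2-yl]-4-{[(4-methoxybenzyl)oxy]methyl}thiolan-2-yl]-2,2-dimethoxyacetate | OC[C@H](C)[C@@H]1[C@@H](C(OC)(OC)C(=O)OC)SC[C@H]1COCc1ccc(OC)cc1 | intermediate
20 | methyl 2,2-dimethoxy-2-[(2S,3S,4R)-4-{[(4-methoxybenzyl)oxy]methyl}-3-[(2R)-1-oxopropan-2-yl]thiolan-2-yl]acetate | O=C[C@H](C)[C@@H]1[C@@H](C(OC)(OC)C(=O)OC)SC[C@H]1COCc1ccc(OC)cc1 | intermediate
21 | methyl 2,2-dimethoxy-2-[(2S,3S,4R)-3-[(2S)-4-methoxybut-3-en-2-yl]-4-{[(4-methoxybenzyl)oxy]methyl}thiolan-2-yl]acetate (E/Z mixture) | COC=C[C@H](C)[C@@H]1[C@@H](C(OC)(OC)C(=O)OC)SC[C@H]1COCc1ccc(OC)cc1 | intermediate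
22 | methyl 2,2-dimethoxy-2-[(2S,3S,4R)-4-{[(4-methoxybenzyl)oxy]methyl}-3-[(2S)-4-oxobutan-2-yl]thiolan-2-yl]acetate | O=CC[C@H](C)[C@@H]1[C@@H](C(OC)(OC)C(=O)OC)SC[C@H]1COCc1ccc(OC)cc1 | intermediate
23 | (2R)-2-(chloromethyl)oxirane | ClC[C@H]1CO1 | starting material
24 | (2R)-1-chloropent-4-en-2-ol | ClC[C@H](O)CC=C | intermediate
25 | (2R)-2-(prop-2-en-1-yl)oxirane | C=CC[C@@H]1CO1 | intermediate
26 | (4R)-hept-1-en-6-yn-4-ol | C#CC[C@H](O)CC=C | intermediate
27 | tert-butyl{[(4R)-hept-1-en-6-yn-4-yl]oxy}dimethylsilane | C#CC[C@H](O[Si](C)(C)C(C)(C)C)CC=C | intermediate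
28 | (E)-alkenylzirconocene chloride from 27 (zirconium on the terminal carbon) | Cl[Zr](/C=C/C[C@H](O[Si](C)(C)C(C)(C)C)CC=C)(C1C=CC=C1)C1C=CC=C1 | intermediate
29 | tert-butyl{[(1E,4R)-1-iodohepta-1,6-dien-4-yl]oxy}dimethylsilane | I/C=C/C[C@H](O[Si](C)(C)C(C)(C)C)CC=C | intermediate
30 | (3S,5E)-3-[(tert-butyldimethylsilyl)oxy]-6-iodohex-5-enal | I/C=C/C[C@H](O[Si](C)(C)C(C)(C)C)CC=O | intermediate
31 | (3S,5E)-3-[(tert-butyldimethylsilyl)oxy]-6-iodohex-5-en-1-ol | I/C=C/C[C@H](O[Si](C)(C)C(C)(C)C)CCO | intermediate
32 | 5-{[(3S,5E)-3-[(tert-butyldimethylsilyl)oxy]-6-iodohex-5-en-1-yl]sulfanyl}-1-phenyl-1H-tetrazole | I/C=C/C[C@H](O[Si](C)(C)C(C)(C)C)CCSc1nnnn1-c1ccccc1 | intermediate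
33 | 5-{[(3S,5E)-3-[(tert-butyldimethylsilyl)oxy]-6-iodohex-5-en-1-yl]sulfonyl}-1-phenyl-1H-tetrazole | I/C=C/C[C@H](O[Si](C)(C)C(C)(C)C)CCS(=O)(=O)c1nnnn1-c1ccccc1 | intermediate
34 | potassium alpha-sulfonyl carbanion of 33 | [K+].I/C=C/C[C@H](O[Si](C)(C)C(C)(C)C)C[CH-]S(=O)(=O)c1nnnn1-c1ccccc1 | intermediate
35 | methyl 2-[(2S,3S,4R)-3-{(2S,4E,7R,9E)-7-[(tert-butyldimethylsilyl)oxy]-10-iododeca-4,9-dien-2-yl}-4-{[(4-methoxybenzyl)oxy]methyl}thiolan-2-yl]-2,2-dimethoxyacetate | I/C=C/C[C@H](O[Si](C)(C)C(C)(C)C)C/C=C/C[C@H](C)[C@@H]1[C@@H](C(OC)(OC)C(=O)OC)SC[C@H]1COCc1ccc(OC)cc1 | intermediate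
36 | methyl 2-[(2S,3S,4R)-3-{(2S,4E,7R,9E)-7-[(tert-butyldimethylsilyl)oxy]-10-iododeca-4,9-dien-2-yl}-4-(hydroxymethyl)thiolan-2-yl]-2,2-dimethoxyacetate | I/C=C/C[C@H](O[Si](C)(C)C(C)(C)C)C/C=C/C[C@H](C)[C@@H]1[C@@H](C(OC)(OC)C(=O)OC)SC[C@H]1CO | intermediate
37 | methyl 2-[(2S,3S,4R)-3-{(2S,4E,7R,9E)-7-[(tert-butyldimethylsilyl)oxy]-10-iododeca-4,9-dien-2-yl}-4-formylthiolan-2-yl]-2,2-dimethoxyacetate | I/C=C/C[C@H](O[Si](C)(C)C(C)(C)C)C/C=C/C[C@H](C)[C@@H]1[C@@H](C(OC)(OC)C(=O)OC)SC[C@H]1C=O | intermediate
38 | tert-butyl(but-3-yn-1-yloxy)dimethylsilane | C#CCCO[Si](C)(C)C(C)(C)C | starting material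
39 | (E)-alkenylzirconocene chloride from 38 | Cl[Zr](/C=C/CCO[Si](C)(C)C(C)(C)C)(C1C=CC=C1)C1C=CC=C1 | intermediate
40 | tert-butyl{[(3E)-4-iodobut-3-en-1-yl]oxy}dimethylsilane | I/C=C/CCO[Si](C)(C)C(C)(C)C | intermediate
41 | (2Z)-but-2-en-2-ylboronic acid | C/C=C(\C)B(O)O | starting material
42 | tert-butyl{[(3E,5E)-5-methylhepta-3,5-dien-1-yl]oxy}dimethylsilane | C/C=C(C)/C=C/CCO[Si](C)(C)C(C)(C)C | intermediate
43 | (2R)-2-hydroxypropanoic acid | C[C@@H](O)C(=O)O | starting material
44 | 2,2-dimethylpropanal | CC(C)(C)C=O | starting material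
45 | (2R,5R)-2-tert-butyl-5-methyl-1,3-dioxolan-4-one (cis) | CC(C)(C)[C@@H]1O[C@H](C)C(=O)O1 | intermediate
46 | (2S)-5-bromo-2-tert-butyl-5-methyl-1,3-dioxolan-4-one | CC(C)(C)[C@@H]1OC(C)(Br)C(=O)O1 | intermediate
47 | (2R)-2-tert-butyl-5-methylidene-1,3-dioxolan-4-one | CC(C)(C)[C@@H]1OC(=C)C(=O)O1 | intermediate
48 | (2R,5S,6R,9R)-2-tert-butyl-6-{2-[(tert-butyldimethylsilyl)oxy]ethyl}-8,9-dimethyl-1,3-dioxaspiro[4.5]dec-7-en-4-one | CC1=C[C@@H](CCO[Si](C)(C)C(C)(C)C)[C@]2(C[C@H]1C)O[C@@H](C(C)(C)C)OC2=O | intermediate
49 | methyl (1S,2R,5R)-2-{2-[(tert-butyldimethylsilyl)oxy]ethyl}-1-hydroxy-4,5-dimethylcyclohex-3-ene-1-carboxylate | CC1=C[C@@H](CCO[Si](C)(C)C(C)(C)C)[C@](O)(C(=O)OC)C[C@H]1C | intermediate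
50 | (triphenylphosphoranylidene)acetate ester of the tertiary hydroxyl of 49 | CC1=C[C@@H](CCO[Si](C)(C)C(C)(C)C)[C@](OC(=O)C=P(c2ccccc2)(c2ccccc2)c2ccccc2)(C(=O)OC)C[C@H]1C | intermediate
51 | (5S,6R,9R)-6-{2-[(tert-butyldimethylsilyl)oxy]ethyl}-4-methoxy-8,9-dimethyl-1-oxaspiro[4.5]deca-3,7-dien-2-one | CC1=C[C@@H](CCO[Si](C)(C)C(C)(C)C)[C@]2(C[C@H]1C)OC(=O)C=C2OC | intermediate
52 | (5S,6R,9R)-6-(2-hydroxyethyl)-4-methoxy-8,9-dimethyl-1-oxaspiro[4.5]deca-3,7-dien-2-one | CC1=C[C@@H](CCO)[C@]2(C[C@H]1C)OC(=O)C=C2OC | intermediate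
53 | 2-[(5S,6R,9R)-4-methoxy-8,9-dimethyl-2-oxo-1-oxaspiro[4.5]deca-3,7-dien-6-yl]acetaldehyde | CC1=C[C@@H](CC=O)[C@]2(C[C@H]1C)OC(=O)C=C2OC | intermediate
54 | (5S,6R,9R)-6-[(2E)-3-iodoprop-2-en-1-yl]-4-methoxy-8,9-dimethyl-1-oxaspiro[4.5]deca-3,7-dien-2-one | CC1=C[C@@H](C/C=C/I)[C@]2(C[C@H]1C)OC(=O)C=C2OC | intermediate
55 | (5S,6R,9R)-4-methoxy-8,9-dimethyl-6-[(2E)-3-(tributylstannyl)prop-2-en-1-yl]-1-oxaspiro[4.5]deca-3,7-dien-2-one | CC1=C[C@@H](C/C=C/[Sn](CCCC)(CCCC)CCCC)[C@]2(C[C@H]1C)OC(=O)C=C2OC | intermediate
56 | 3-lithio derivative of 55 (lithium on tetronate C3) | CC1=C[C@@H](C/C=C/[Sn](CCCC)(CCCC)CCCC)[C@]2(C[C@H]1C)OC(=O)C([Li])=C2OC | intermediate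
57 | secondary carbinol (both epimers): thiolane C4 of 37 bears CH(OH) bonded to tetronate C3 of 55 | I/C=C/C[C@H](O[Si](C)(C)C(C)(C)C)C/C=C/C[C@H](C)[C@@H]1[C@@H](C(OC)(OC)C(=O)OC)SC[C@H]1C(O)C1=C(OC)[C@@]2(C[C@@H](C)C(C)=C[C@H]2C/C=C/[Sn](CCCC)(CCCC)CCCC)OC1=O | intermediate
58 | seco ketone: thiolane C4–CO–tetronate C3, with (E)-iodoalkene and (E)-alkenylstannane termini | I/C=C/C[C@H](O[Si](C)(C)C(C)(C)C)C/C=C/C[C@H](C)[C@@H]1[C@@H](C(OC)(OC)C(=O)OC)SC[C@H]1C(=O)C1=C(OC)[C@@]2(C[C@@H](C)C(C)=C[C@H]2C/C=C/[Sn](CCCC)(CCCC)CCCC)OC1=O | intermediate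
59 | protected macrocycle: tetronate 4-O-methyl ether, carbinol tert-butyldimethylsilyl ether, keto acid as dimethyl ketal methyl ester | CC1=C[C@H]2C/C=C/C=C/C[C@H](O[Si](C)(C)C(C)(C)C)C/C=C/C[C@H](C)[C@@H]3[C@@H](C(OC)(OC)C(=O)OC)SC[C@H]3C(=O)C3=C(OC)[C@@]2(C[C@H]1C)OC3=O | intermediate
60 | macrocyclic 3-acyl tetronic acid: carbinol silyl ether, dimethyl ketal methyl ester | CC1=C[C@H]2C/C=C/C=C/C[C@H](O[Si](C)(C)C(C)(C)C)C/C=C/C[C@H](C)[C@@H]3[C@@H](C(OC)(OC)C(=O)OC)SC[C@H]3C(=O)C3=C(O)[C@@]2(C[C@H]1C)OC3=O | intermediate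
61 | macrocyclic 3-acyl tetronic acid: carbinol silyl ether, 2,2-dimethoxy acetic acid | CC1=C[C@H]2C/C=C/C=C/C[C@H](O[Si](C)(C)C(C)(C)C)C/C=C/C[C@H](C)[C@@H]3[C@@H](C(OC)(OC)C(=O)O)SC[C@H]3C(=O)C3=C(O)[C@@]2(C[C@H]1C)OC3=O | intermediate
62 | CNP0224658.3: thiolane (2S,3S,4R), side-chain CH(CH3) (S), carbinol (R), ring-A CH (R), spiro carbon (S), ring-A CH(CH3) (R) | CC1=C[C@H]2C/C=C/C=C/C[C@H](O)C/C=C/C[C@H](C)[C@@H]3[C@@H](C(=O)C(=O)O)SC[C@H]3C(=O)C3=C(O)[C@@]2(C[C@H]1C)OC3=O | target

## Step count and least certain steps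

Total: 40 steps. Longest linear sequence: 20 steps (steps 1, 2, 4, 5, 6, 7, 9, 10, 11, 12, 13, 21, 22, 23, 35, 36, 37, 38, 39, 40).

**Step 9 (key step).** The most likely failures are three. The unsubstituted ring CH2 may migrate instead of the chain-bearing carbon, which would give a regioisomeric ring expansion, because a secondary alkyl radical is only moderately better than a primary one. The ylide may fragment by intramolecular proton transfer and ring opening. A second carbene may be transferred to the product sulfide once the thietane runs low. Fallback, from 11 back to 17: potassium thioacetate in DMF displaces only the primary mesylate of 11 and gives the primary thioacetate F1. Methanolysis (K2CO3, MeOH) frees the thiol, which is alkylated in the same flask with methyl 3-bromo-2-oxopropanoate to the alpha-thio keto ester sulfide F2. K2CO3 in MeCN then forms the enolate between sulfur and the keto ester, and it closes 5-exo-tet on the secondary mesylate with inversion. This is an ordinary intramolecular enolate C-alkylation; it makes the C2–C3 bond and gives 17 with the same configuration at C3.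

**Step 4.** Loss of the 4-methoxybenzyloxide from the enolate by beta-elimination, and erosion of facial selectivity in the partly mismatched pairing of auxiliary and aldehyde, are the likely problems. Fallback, from 3 back to 11: the boron dienolate of the N-crotonyl imide F3 (Bu2BOTf, Et3N) reacts with 3 at its alpha carbon to give the alpha-vinyl syn-aldol adduct F4, which has no beta leaving group. LiBH4 gives the vinyl diol F5, and MsCl gives the vinyl bis-mesylate F6. Ozonolysis with NaBH4 work-up turns the vinyl group into the hydroxymethyl bis-mesylate F7. 4-Methoxybenzyl trichloroacetimidate with catalytic acid then gives 11.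

**Step 7.** Slow 4-exo-tet closure at the hindered secondary mesylate would let elimination and intermolecular sulfide formation take over. Fallback, from 10 back to 13: selective tosylation of the primary hydroxyl gives the primary monotosylate F8. A Mitsunobu reaction with thioacetic acid at the carbinol (inversion) gives the secondary thioacetate F9. K2CO3 in MeOH frees the thiolate, which closes on the unhindered primary tosylate to give 13.

**Step 30.** Addition of the crowded tertiary alcohol to the ketene ylide may be sluggish, so that the reagent decomposes at reflux before the ester ylide forms. Fallback, from 49 back to 51: acetylation (Ac2O, DMAP, Et3N) gives the tertiary acetate F10. LiN(SiMe3)2 in THF at −78 °C brings about Dieckmann cyclisation of the acetate enolate onto the methyl ester, which gives the spiro tetronic acid F11. O-Methylation (Me2SO4, K2CO3, acetone) then gives 51.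

**Step 37.** The thioether may sequester the catalyst, and oligomerisation or protodestannylation may compete during the slow ring closure. Fallback, from 54 and 37 back to 59: Miyaura borylation of 54 (bis(pinacolato)diboron, PdCl2(dppf), KOAc) gives the alkenyl pinacol boronate F12. Lithiation with LiN(i-Pr)2 and addition to 37 gives the boronate carbinol F13. Dess–Martin oxidation gives the boronate ketone F14. An intramolecular Suzuki–Miyaura coupling (Pd(PPh3)4, aq. K3PO4, THF, high dilution) then closes the diene to 59.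

## Further compounds

F1 | step 9 | primary thioacetate with the secondary mesylate of 11 intact | CC(=O)SC[C@@H](COCc1ccc(OC)cc1)[C@H](OS(C)(=O)=O)[C@@H](C)CO[Si](c1ccccc1)(c1ccccc1)C(C)(C)C
F2 | step 9 | methyl 2-oxo-3-sulfanylpropanoate thioether of the chain (alpha-thio keto ester, secondary mesylate intact) | COC(=O)C(=O)CSC[C@@H](COCc1ccc(OC)cc1)[C@H](OS(C)(=O)=O)[C@@H](C)CO[Si](c1ccccc1)(c1ccccc1)C(C)(C)C
F3 | step 4 | (4S)-4-benzyl-3-[(2E)-but-2-enoyl]-1,3-oxazolidin-2-one | C/C=C/C(=O)N1[C@@H](Cc2ccccc2)COC1=O
F4 | step 4 | alpha-vinyl syn-aldol adduct of F3 and 3 | O=C1OC[C@H](Cc2ccccc2)N1C(=O)[C@@H](C=C)[C@H](O)[C@@H](C)CO[Si](c1ccccc1)(c1ccccc1)C(C)(C)C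
F5 | step 4 | 2-vinyl 1,3-diol | OC[C@@H](C=C)[C@H](O)[C@@H](C)CO[Si](c1ccccc1)(c1ccccc1)C(C)(C)C
F6 | step 4 | 2-vinyl bis-mesylate | CS(=O)(=O)OC[C@@H](C=C)[C@H](OS(C)(=O)=O)[C@@H](C)CO[Si](c1ccccc1)(c1ccccc1)C(C)(C)C
F7 | step 4 | 2-(hydroxymethyl) bis-mesylate | CS(=O)(=O)OC[C@@H](CO)[C@H](OS(C)(=O)=O)[C@@H](C)CO[Si](c1ccccc1)(c1ccccc1)C(C)(C)C
F8 | step 7 | primary monotosylate of 10 | Cc1ccc(cc1)S(=O)(=O)OC[C@@H](COCc1ccc(OC)cc1)[C@H](O)[C@@H](C)CO[Si](c1ccccc1)(c1ccccc1)C(C)(C)C
F9 | step 7 | secondary thioacetate (inverted) with primary tosylate | Cc1ccc(cc1)S(=O)(=O)OC[C@@H](COCc1ccc(OC)cc1)[C@@H](SC(C)=O)[C@@H](C)CO[Si](c1ccccc1)(c1ccccc1)C(C)(C)C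
F10 | step 30 | tertiary acetate of 49 | CC1=C[C@@H](CCO[Si](C)(C)C(C)(C)C)[C@](OC(C)=O)(C(=O)OC)C[C@H]1C
F11 | step 30 | (5S,6R,9R)-6-{2-[(tert-butyldimethylsilyl)oxy]ethyl}-4-hydroxy-8,9-dimethyl-1-oxaspiro[4.5]deca-3,7-dien-2-one | CC1=C[C@@H](CCO[Si](C)(C)C(C)(C)C)[C@]2(C[C@H]1C)OC(=O)C=C2O
F12 | step 37 | (E)-alkenyl pinacol boronate analogue of 55 | CC1=C[C@@H](C/C=C/B3OC(C)(C)C(C)(C)O3)[C@]2(C[C@H]1C)OC(=O)C=C2OC
F13 | step 37 | carbinol analogue of 57 with the pinacol boronate in place of the stannane | I/C=C/C[C@H](O[Si](C)(C)C(C)(C)C)C/C=C/C[C@H](C)[C@@H]1[C@@H](C(OC)(OC)C(=O)OC)SC[C@H]1C(O)C1=C(OC)[C@@]2(C[C@@H](C)C(C)=C[C@H]2C/C=C/B3OC(C)(C)C(C)(C)O3)OC1=O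
F14 | step 37 | ketone analogue of 58 with the pinacol boronate in place of the stannane | I/C=C/C[C@H](O[Si](C)(C)C(C)(C)C)C/C=C/C[C@H](C)[C@@H]1[C@@H](C(OC)(OC)C(=O)OC)SC[C@H]1C(=O)C1=C(OC)[C@@]2(C[C@@H](C)C(C)=C[C@H]2C/C=C/B3OC(C)(C)C(C)(C)O3)OC1=O
A1 | alternative 1 | 20-membered beta-keto macrolactone (thiolane C4–CO–CH2–CO–O–spiro carbon, methyl ester on the spiro carbon) | CC1=C[C@H]2C/C=C/C=C/C[C@H](O[Si](C)(C)C(C)(C)C)C/C=C/C[C@H](C)[C@@H]3[C@@H](C(OC)(OC)C(=O)OC)SC[C@H]3C(=O)CC(=O)O[C@]2(C[C@H]1C)C(=O)OC
A2 | alternative 1 | protected target (carbinol silyl ether, dimethyl ketal methyl ester), identical with 60 | CC1=C[C@H]2C/C=C/C=C/C[C@H](O[Si](C)(C)C(C)(C)C)C/C=C/C[C@H](C)[C@@H]3[C@@H](C(OC)(OC)C(=O)OC)SC[C@H]3C(=O)C3=C(O)[C@@]2(C[C@H]1C)OC3=O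
A3 | alternative 2 | 3-[(4-methoxybenzyl)oxy]-5,6-dimethyl-6-[(1Z)-4-(tert-butyldimethylsilyloxy)but-1-en-1-yl]oxan-2-one (5-methyl cis to the 6-alkenyl group) | O=C1O[C@](C)(/C=C\CCO[Si](C)(C)C(C)(C)C)[C@H](C)CC1OCc1ccc(OC)cc1
A4 | alternative 2 | 1-(4-methoxybenzyloxy)-4,5-dimethyl-2-[2-(tert-butyldimethylsilyloxy)ethyl]cyclohex-3-ene-1-carboxylic acid | CC1=C[C@@H](CCO[Si](C)(C)C(C)(C)C)[C@](OCc2ccc(OC)cc2)(C(=O)O)C[C@H]1C
A5 | alternative 3 | (2R,5R)-2-{2-[(tert-butyldimethylsilyl)oxy]ethyl}-4,5-dimethylcyclohex-3-en-1-one | CC1=C[C@@H](CCO[Si](C)(C)C(C)(C)C)C(=O)C[C@H]1C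
A6 | alternative 3 | methyl 3-lithio-3-methoxyacrylate (lithium cis to the ester) | CO/C([Li])=C/C(=O)OC
A7 | alternative 3 | 4-methoxy-8,9-dimethyl-6-[2-(tert-butyldimethylsilyloxy)ethyl]-1-oxaspiro[4.5]deca-3,7-dien-2-one, identical with 51 | CC1=C[C@@H](CCO[Si](C)(C)C(C)(C)C)[C@]2(C[C@H]1C)OC(=O)C=C2OC
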